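The readings were generated by integration for an exercise, noise included.

Amounts first: grey gets 0.10 M of Z at once, red gets 0.054 M in 2 portions, both get 0.12 mM of Q, and you suspected the portions would part them. I reckon they won't, following one Z molecule to its fork: E or G.

all flasks: Q 0.12 mM
- east: Z 0.054 M (in portions, 2); J 8.5 µM; temperature 0 °C; run made earlier; portions every 2.0 h
- north-west: Z 0.054 M (in portions, 2); J 16 µM; temperature 11 °C; run made earlier; portions every 2.0 h
- west: Z 0.067 M (in portions, 2); J 24 µM; temperature 0 °C; run made earlier; portions every 2.0 h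
- grey: Z 0.10 M; J 15 µM; temperature 5 °C; everything together at the start; time 20 h
- red: Z 0.054 M (in portions, 2); J 24 µM; temperature 5 °C; the portions of Z follow each other after 2.0 h, the first at the start; time 20 h

- east (time / h: E / %, G / %): 0.833: 0, 0.5; 1.33: 0, 0; 2.00: 0.6, 1.4; 4.00: 6.7, 2.5; 6.00: 13.2, 3.8; 10.0: 30.8, 5.7
- north-west (time / h: E / %, G / %): 0.667: 1.0, 0.9; 2.00: 7.9, 4.9; 4.00: 33.4, 11.3; 5.00: 44.3, 12.8; 8.00: 63.9, 17.0; 10.0: 71.0, 18.4
- west (time / h: E / %, G / %): 0.833: 0, 0.8; 2.50: 1.8, 1.7; 5.00: 6.8, 3.4; 8.00: 16.8, 5.5; 10.0: 23.9, 6.8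

(standard deviation of a reading: 0.5 percentage points)

- what was read earlier has a scatter of 0.5 percentage points, one standard deviation

* the winner by share of E in all that became E or G; "neither" if no more than 2 percentage points parts them (grey / red / neither)
* share of E in all that became E or G, grey
* share of E in all that became E or G, red

I assume both gains are first order in cZ, so cZ cancels from f, the E gained per G gained over a stretch (a selectivity factor). West, with more J than east at equal temperature, reads f = 5.46 from 8.00 h to 10.0 h, and east reads 9.26 from 6.00 h to 10.0 h, so west stands lower than east; with cZ cancelled, I assume J removes its own amount of catalyst and divide f by cQ − cJ. Late stretches give: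

east, 6.00 h to 10.0 h: f = 9.26, f/(cQ − cJ) = 83.1 /mM

north-west, 5.00 h to 10.0 h: f = 4.77, f/(cQ − cJ) = 45.8 /mM

5 °C lies near the middle of that range, so the geometric mean gives the fork constant g = f/(cQ − cJ) 61.7 /mM. East's G gain is just 1.9 percentage points, so g is a rough reading.

grey: f = 6.48, late share f/(1 + f) = 86.6%

red: f = 5.92, late share 85.6%

The poor start costs something: north-west's whole share at 10.0 h lies 3.2 points below its late share. Taking that from both, I say grey 83.4%, red 82.3%, and the gap of 1.0 point is less than 2 points: neither.

The forecast also says neither, with grey 80% (74% to 85%) and red 81% (76% to 85%), and its grey stands lower than mine: “The two end up close”.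

The simulation gives neither: grey 82.1%, red 81.9%.

    Z + D → D + E (k = 1300 /M/h, Ea = 58.0 kJ/mol)
    Z → G (k = 0.0190 /h, Ea = 98.0 kJ/mol)
    Q → D (k = 0.280 /h, Ea = 88.0 kJ/mol)
    D + J → L (k = 87000 /M/h, Ea = 37.0 kJ/mol)
    (constants at 5 °C)

In red at 7.97 h, Z goes to E 5.7 times as fast as to G, beside the f of 5.92 that I reckoned for red's late stretch. Changing cZ alone from red to grey shifts the share by 0 points.

Now red kept at 30 °C: going from 5 °C to 30 °C is 2.3 times the step from 0 °C to 11 °C, over which g changed by the factor 0.551, so g comes to 15.7 /mM, f to 1.51 and the late share to 60.2%. That flask gives 58.5%.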